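What would this flask hold after 1.0 h, and how would the substrate that had reacted divide between target and side product? I had these recipes and runs:

all flasks: initiator 8 mol%
- birch: substrate 10 mM; coupling partner 1.2 equiv; transfer agent 20 mM; run made earlier
- larch: substrate 40 mM; coupling partner 1.2 equiv; transfer agent 20 mM; run made earlier
- cedar: substrate 20 mM; coupling partner 1.2 equiv; transfer agent 30 mM; run made earlier
- flask: substrate 20 mM; coupling partner 1.20 equiv; transfer agent 20.0 mM; time 1.0 h

| run | time / min | substrate / % | target / % | side product / % |
|---|---|---|---|---|
| birch | 5.00 | 99.2 | 0.5 | 0 |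
| birch | 10.0 | 98.7 | 1.0 | 0.7 |
| birch | 15.0 | 97.9 | 1.2 | 1.2 |
| birch | 20.0 | 97.6 | 1.5 | 1.6 |
| birch | 25.0 | 96.3 | 1.8 | 2.0 |
| birch | 30.0 | 95.7 | 2.3 | 2.1 |
| birch | 40.0 | 94.6 | 2.8 | 2.0 |
| larch | 3.00 | 98.4 | 1.1 | 0 |
| larch | 4.00 | 98.3 | 1.1 | 0.1 |
| larch | 6.00 | 97.3 | 2.2 | 0.7 |
| larch | 10.0 | 95.5 | 3.2 | 0.9 |
| larch | 15.0 | 93.8 | 4.3 | 1.0 |
| larch | 25.0 | 90.5 | 8.0 | 1.7 |
| larch | 40.0 | 85.3 | 12.2 | 2.2 |
| cedar | 3.00 | 99.4 | 0.4 | 0.2 |
| cedar | 5.00 | 99.8 | 0.5 | 0.4 |
| cedar | 10.0 | 98.1 | 1.2 | 1.0 |
| cedar | 20.0 | 96.4 | 2.7 | 1.0 |
| cedar | 40.0 | 93.8 | 3.7 | 2.2 |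

(each reading ± 0.3 percentage points)

- the analysis behind the earlier runs scatters by 0.3 percentage points, standard deviation
- steps under discussion: 2 idle radical -> ended radicals; substrate + initiating radical -> capped initiator + first chain carrier; initiator -> 2 initiating radical; coupling partner + first chain carrier -> target + second chain carrier; 2 second chain carrier -> ended chains; transfer agent + first chain carrier -> side product + idle radical; substrate + second chain carrier -> released group + first chain carrier

- the substrate in the flask at 1.0 h, as a percentage of the substrate charged
- the target in the flask at 1.0 h, as a percentage of the substrate charged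
- the side product in the flask at 1.0 h, as a percentage of the substrate charged

Among the steps under discussion, the first chain carrier has two takers: coupling partner gives target, and transfer agent gives side product. So I asked first how that split moved with the charges. I used a selectivity factor S. It is target over side product at the last reading, divided by charged coupling partner over charged transfer agent. Birch, larch and cedar read 2.33, 2.31 and 2.10, and S averaged over these runs came to 2.25.

How much side product, then? Its last readings were 2.0 %, 2.2 % and 2.2 %, although substrate ran from 10 mM to 40 mM with initiator at 8 mol%. Scaling their mean in proportion to time gave 3.20 % side product at 1.0 h.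

With a charged ratio of 1.20, my first round gave 8.64 % target. I put that back in: the mean ratio over the run became 1.18, and target became 8.46 %. Substrate, target and side product had summed to about 99.6 % at the last readings, so I took substrate as the remainder, 88.3 %.

The forecast, holding that “the target is competitive capture”, gave 88.5 % substrate, 8 % target and 3 % side product, lower than mine in target and side product and close to mine in substrate.

The flask gave 87.5 % substrate, 9.01 % target and 3.48 % side product.

    2 idle radical → ended radicals (k = 1.20 × 10⁷ M⁻¹ s⁻¹)
    substrate + initiating radical → capped initiator + first chain carrier (k = 5.40 × 10⁵ M⁻¹ s⁻¹)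
    initiator → 2 initiating radical (k = 0.00410 min⁻¹)
    coupling partner + first chain carrier → target + second chain carrier (k = 2.20 × 10⁵ M⁻¹ s⁻¹)
    2 second chain carrier → ended chains (k = 1.00 × 10⁸ M⁻¹ s⁻¹)
    transfer agent + first chain carrier → side product + idle radical (kL = 1.00 × 10⁵ M⁻¹ s⁻¹)
    substrate + second chain carrier → released group + first chain carrier (k = 23000 M⁻¹ s⁻¹)

S with the charged ratio gives target over side product of 2.70, and this flask shows 2.59. The neighbouring flask was charged with 5.0 mM of substrate at the same equivalents, so its charge was 6.00 mM of coupling partner against 20.0 mM of transfer agent, a ratio of 0.300. S then gives 0.675. At 1.0 h that neighbour holds 3.49 % side product, about what this flask holds, and 2.29 % target, a ratio of 0.656.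

The data stem from a simulated flask for substances that don't exist, and the scatter is random.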